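The isoflavone is cut at C2=C3 of pyranone ring C. C2 is a bare CH flanked by O1 and C3, so this alkene can be made from two terminal alkenes: an O-vinyl ether on ring A and the methylene of an α-aryl enone. One ring-closing metathesis then forges C2=C3, closes ring C and expels ethene, with every substituent of rings A and B already in place. The precursor 23 is a fully silylated 1,2-diarylprop-2-en-1-one carrying the O1 vinyl group. It is assembled from ring A aldehyde 9 and ring B alkenyl triflate 20 by CrCl2/NiCl2-mediated coupling and oxidation, and fluoride finishes the synthesis.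

Key step: step 14

Remark: TBS = tert-butyldimethylsilyl, MOM = methoxymethyl; alcohol 22 is formed and used as a racemate because its only stereocentre is removed in step 13, and the target has no stereocentre.

Step 1
Reactants: 1 2-bromoresorcinol (2-bromobenzene-1,3-diol)
Product: 2 2-bromo-1,3-bis(tert-butyldimethylsilyloxy)benzene
Conditions: TBSCl, imidazole, DMF, rt
Reagents that add atoms: tert-butyldimethylsilyl chloride, CC(C)(C)[Si](C)(C)Cl
Why: Imidazole-promoted silylation of both phenols (substitution at silicon) should be clean and installs the fluoride-labile groups that ring A carries to the end.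

Step 2
Reactants: 2 2-bromo-1,3-bis(tert-butyldimethylsilyloxy)benzene; 3 2-methylbut-3-en-2-ol
Product: 5 4-[2,6-bis(tert-butyldimethylsilyloxy)phenyl]-2-methylbutan-2-ol, via B-alkyl-9-BBN adduct 4 (not isolated)
Conditions: 3, 9-BBN-H (2.1 equiv), THF, 0 °C → rt; then 2, Pd(OAc)2 (5 mol%), SPhos, K3PO4, H2O, THF, 65 °C
Reagents that add atoms: none
Why: Anti-Markovnikov hydroboration of the terminal alkene (the hydroxyl takes up the second equivalent of borane) followed by B-alkyl Suzuki–Miyaura coupling should attach the whole 3-hydroxy-3-methylbutyl chain at once, the bulky biarylphosphine being chosen because the C–Br bond sits between two silyloxy groups.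

Step 3
Reactants: 5 4-[2,6-bis(tert-butyldimethylsilyloxy)phenyl]-2-methylbutan-2-ol
Product: 7 3,5-bis(tert-butyldimethylsilyloxy)-4-(3-hydroxy-3-methylbutyl)phenol, via arylboronic pinacol ester 6 (not isolated)
Conditions: [Ir(OMe)(cod)]2 (1.5 mol%), 4,4'-di-tert-butyl-2,2'-bipyridine, B2pin2 (1.5 equiv), THF, 70 °C; then KHSO5 (as 2KHSO5·KHSO4·K2SO4), acetone–H2O, 0 °C
Reagents that add atoms: bis(pinacolato)diboron, CC1(C)OB(OC1(C)C)B1OC(C)(C)C(C)(C)O1 (boron of 6); potassium peroxymonosulfate, [K+].[O-]S(=O)(=O)OO (oxygen of 7)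
Why: Sterically governed iridium-catalysed C–H borylation should select the only ring C–H that has no ortho substituent (para to the side chain), and brief oxidation of the boronate (borylation–oxidation sequence) should then give the symmetric phenol without loss of the aryl silyl ethers.

Step 4
Reactants: 7 3,5-bis(tert-butyldimethylsilyloxy)-4-(3-hydroxy-3-methylbutyl)phenol
Product: 8 2,4-bis(tert-butyldimethylsilyloxy)-6-hydroxy-3-(3-hydroxy-3-methylbutyl)benzaldehyde
Conditions: MgCl2, Et3N, (CH2O)n, THF, reflux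
Reagents that add atoms: paraformaldehyde (formaldehyde), C=O
Why: Magnesium phenoxide-directed ortho-formylation (Casnati–Skattebøl reaction) delivers formaldehyde next to the free hydroxyl only, and because the two ortho positions of 7 are equivalent a single aldehyde should result.

Step 5
Reactants: 8 2,4-bis(tert-butyldimethylsilyloxy)-6-hydroxy-3-(3-hydroxy-3-methylbutyl)benzaldehyde
Product: 9 2,4-bis(tert-butyldimethylsilyloxy)-6-(ethenyloxy)-3-(3-hydroxy-3-methylbutyl)benzaldehyde
Conditions: Cu(OAc)2 (1 equiv), 2,4,6-trivinylcyclotriboroxane–pyridine complex, pyridine, CH2Cl2, rt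
Reagents that add atoms: 2,4,6-trivinylcyclotriboroxane–pyridine complex, C=CB1OB(C=C)OB(C=C)O1.c1ccncc1
Why: Copper-mediated oxidative O-vinylation of the phenol by a vinylboron reagent (Chan–Lam coupling) runs at room temperature under weakly basic conditions that should spare the aldehyde, the silyl ethers and the unreactive tertiary alcohol.

Step 6
Reactants: 10 resorcinol (benzene-1,3-diol)
Product: 11 1,3-bis(methoxymethoxy)benzene
Conditions: MOMCl, iPr2NEt, CH2Cl2, 0 °C → rt
Reagents that add atoms: chloromethyl methyl ether, COCCl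
Why: O-Alkylation of both phenols (Williamson-type acetal formation) gives the bis-acetal whose oxygens direct the two lithiations that follow.

Step 7
Reactants: 11 1,3-bis(methoxymethoxy)benzene; 12 prenyl bromide (1-bromo-3-methylbut-2-ene)
Product: 14 1,3-bis(methoxymethoxy)-2-(3-methylbut-2-enyl)benzene, via C2 aryllithium 13 (not isolated)
Conditions: n-BuLi, THF, 0 °C → rt; then 12, −78 °C → rt
Reagents that add atoms: none
Why: Directed ortho-metalation occurs at C2 between the two acetal oxygens, and the aryllithium should be alkylated by the primary allylic bromide at its unsubstituted terminus.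

Step 8
Reactants: 14 1,3-bis(methoxymethoxy)-2-(3-methylbut-2-enyl)benzene
Product: 16 1-[2,4-bis(methoxymethoxy)-3-(3-methylbut-2-enyl)phenyl]ethanone, via C4 aryllithium 15 (not isolated)
Conditions: n-BuLi, TMEDA, THF, 0 °C; then MeC(O)N(OMe)Me, −78 °C → rt; then H2O
Reagents that add atoms: N-methoxy-N-methylacetamide, CC(=O)N(C)OC
Why: The second directed ortho-metalation can only take place at the equivalent C4/C6 positions, and acylation of the aryllithium by the Weinreb amide stops at the ketone because the chelated tetrahedral adduct survives until work-up.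

Step 9
Reactants: 16 1-[2,4-bis(methoxymethoxy)-3-(3-methylbut-2-enyl)phenyl]ethanone
Product: 17 1-[2,4-dihydroxy-3-(3-methylbut-2-enyl)phenyl]ethanone
Conditions: 3 M HCl (aq), MeOH, 45 °C
Reagents that add atoms: none
Why: Acid-catalysed acetal cleavage removes both MOM groups under conditions that an ortho-prenyl phenol normally tolerates, since closure to the chroman needs stronger acid.

Step 10
Reactants: 17 1-[2,4-dihydroxy-3-(3-methylbut-2-enyl)phenyl]ethanone
Product: 18 1-[2,4-bis(tert-butyldimethylsilyloxy)-3-(3-methylbut-2-enyl)phenyl]ethanone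
Conditions: TBSOTf, 2,6-lutidine, CH2Cl2, −78 → 0 °C
Reagents that add atoms: tert-butyldimethylsilyl trifluoromethanesulfonate, CC(C)(C)[Si](C)(C)OS(=O)(=O)C(F)(F)F
Why: The silyl triflate with a hindered pyridine base should silylate both phenols, including the hydrogen-bonded and flanked 2-hydroxyl, at a temperature at which the ketone is not turned into its silyl enol ether.

Step 11
Reactants: 18 1-[2,4-bis(tert-butyldimethylsilyloxy)-3-(3-methylbut-2-enyl)phenyl]ethanone
Product: 20 1-[2,4-bis(tert-butyldimethylsilyloxy)-3-(3-methylbut-2-enyl)phenyl]ethenyl trifluoromethanesulfonate, via lithium enolate 19 (not isolated)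
Conditions: LiN(SiMe3)2, THF, −78 °C; then N-(5-chloro-2-pyridyl)triflimide, −78 → −20 °C; Et3N-deactivated silica
Reagents that add atoms: N-(5-chloropyridin-2-yl)-1,1,1-trifluoro-N-(trifluoromethylsulfonyl)methanesulfonamide, FC(F)(F)S(=O)(=O)N(c1ccc(Cl)cn1)S(=O)(=O)C(F)(F)F
Why: Kinetic deprotonation of the methyl ketone and O-sulfonylation of the lithium enolate by the reactive pyridyl triflimide at low temperature (enol triflate formation) should give the 1-arylvinyl triflate before silyl transfer from the neighbouring aryl ether can set in.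

Step 12
Reactants: 9 2,4-bis(tert-butyldimethylsilyloxy)-6-(ethenyloxy)-3-(3-hydroxy-3-methylbutyl)benzaldehyde; 20 1-[2,4-bis(tert-butyldimethylsilyloxy)-3-(3-methylbut-2-enyl)phenyl]ethenyl trifluoromethanesulfonate
Product: 22 racemic 1-[2,4-bis(tert-butyldimethylsilyloxy)-6-(ethenyloxy)-3-(3-hydroxy-3-methylbutyl)phenyl]-2-[2,4-bis(tert-butyldimethylsilyloxy)-3-(3-methylbut-2-enyl)phenyl]prop-2-en-1-ol, via alkenylchromium dichloride 21 (not isolated)
Conditions: CrCl2 (5 equiv), NiCl2 (3 mol%), DMF, rt; aq. NaHCO3 work-up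
Reagents that add atoms: none
Why: In the Nozaki–Hiyama–Kishi reaction zerovalent nickel (formed from NiCl2 by CrCl2) inserts into the alkenyl triflate and passes the alkenyl group to chromium, and the alkenylchromium reagent adds only to the aldehyde, leaving silyl ethers, vinyl ether and the free tertiary alcohol alone, while the new carbinol centre forms without control (racemate) and is erased in step 13.

Step 13
Reactants: 22 racemic 1-[2,4-bis(tert-butyldimethylsilyloxy)-6-(ethenyloxy)-3-(3-hydroxy-3-methylbutyl)phenyl]-2-[2,4-bis(tert-butyldimethylsilyloxy)-3-(3-methylbut-2-enyl)phenyl]prop-2-en-1-ol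
Product: 23 1-[2,4-bis(tert-butyldimethylsilyloxy)-6-(ethenyloxy)-3-(3-hydroxy-3-methylbutyl)phenyl]-2-[2,4-bis(tert-butyldimethylsilyloxy)-3-(3-methylbut-2-enyl)phenyl]prop-2-en-1-one
Conditions: Dess–Martin periodinane, NaHCO3, CH2Cl2, 0 °C → rt (crude 22 used directly)
Reagents that add atoms: none
Why: Buffered Dess–Martin oxidation should convert the benzylic and allylic secondary alcohol into the ketone, whereas the tertiary alcohol cannot be oxidised and the bicarbonate keeps acetic acid away from the vinyl ether.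

Step 14
Reactants: 23 1-[2,4-bis(tert-butyldimethylsilyloxy)-6-(ethenyloxy)-3-(3-hydroxy-3-methylbutyl)phenyl]-2-[2,4-bis(tert-butyldimethylsilyloxy)-3-(3-methylbut-2-enyl)phenyl]prop-2-en-1-one
Product: 24 5,7-bis(tert-butyldimethylsilyloxy)-3-[2,4-bis(tert-butyldimethylsilyloxy)-3-(3-methylbut-2-enyl)phenyl]-6-(3-hydroxy-3-methylbutyl)-4H-chromen-4-one
Conditions: RuCl2(H2IMes)(=CH-C6H4-2-OiPr) (second-generation Hoveyda–Grubbs catalyst, 15 mol% in portions), 1,4-benzoquinone (10 mol%), toluene (0.005 M), 100 °C, Ar sparge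
Reagents that add atoms: none
Why: Proposed new method: the catalyst RuCl2(H2IMes)(=CH-C6H4-2-OiPr) should exchange first with the unhindered O-vinyl group of ring A to give an aryloxycarbene [Ru]=CH–OAr held within reach of the 1,1-disubstituted enone alkene, to which it adds by intramolecular [2+2] cycloaddition; retro-[2+2] of the ruthenacyclobutane then releases the C2=C3 bond and [Ru]=CH2, which carries the chain with loss of ethene. The closest known reaction types are ring-closing metathesis of aryl vinyl ethers with styrenes to benzofurans and 4H-chromenes and of aryl acrylates with styrenes to coumarins, but closure of an aryl enol ether onto an α-aryl enone to a chromen-4-one has not been shown, hence the label. Ring C is closed as a six-membered ring with the new double bond endocyclic (C2 from the vinyl ether, C3 from the enone), and the gain of the conjugated 4-pyranone together with removal of ethene by the argon stream supplies the driving force that the stabilised aryloxycarbene lacks. No stereocentre is created. The step needs chemoselectivity for the two terminal alkenes over the trisubstituted prenyl alkene, which is secured by the low metathesis reactivity of trisubstituted alkenes, by the inability of the prenyl group to reach either partner in a small ring and by sweeping out ethene so that ethenolysis of the prenyl group is suppressed, while high dilution disfavours intermolecular coupling.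

Step 15
Reactants: 24 5,7-bis(tert-butyldimethylsilyloxy)-3-[2,4-bis(tert-butyldimethylsilyloxy)-3-(3-methylbut-2-enyl)phenyl]-6-(3-hydroxy-3-methylbutyl)-4H-chromen-4-one
Product: 25 5,7-dihydroxy-3-[2,4-dihydroxy-3-(3-methylbut-2-enyl)phenyl]-6-(3-hydroxy-3-methylbutyl)-4H-chromen-4-one (CNP0076924.0)
Conditions: Bu4NF, AcOH, THF, 0 °C → rt
Reagents that add atoms: none
Why: Acetic acid-buffered fluoride cleaves the four aryl silyl ethers (desilylation) under conditions in which the prenyl group, the tertiary alcohol and the isoflavone ring are stable, so no acid-induced chroman formation can interfere.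

Compound list
1 | 2-bromoresorcinol (2-bromobenzene-1,3-diol) | Oc1cccc(O)c1Br | starting material
2 | 2-bromo-1,3-bis(tert-butyldimethylsilyloxy)benzene | CC(C)(C)[Si](C)(C)Oc1cccc(O[Si](C)(C)C(C)(C)C)c1Br | intermediate
3 | 2-methylbut-3-en-2-ol | C=CC(C)(C)O | starting material
4 | 9-[3-(9-borabicyclo[3.3.1]nonan-9-yloxy)-3-methylbutyl]-9-borabicyclo[3.3.1]nonane | CC(C)(CCB1C2CCCC1CCC2)OB1C2CCCC1CCC2 | intermediate (not isolated)
5 | 4-[2,6-bis(tert-butyldimethylsilyloxy)phenyl]-2-methylbutan-2-ol | CC(C)(O)CCc1c(O[Si](C)(C)C(C)(C)C)cccc1O[Si](C)(C)C(C)(C)C | intermediate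
6 | 4-[2,6-bis(tert-butyldimethylsilyloxy)-4-(4,4,5,5-tetramethyl-1,3,2-dioxaborolan-2-yl)phenyl]-2-methylbutan-2-ol | CC(C)(O)CCc1c(O[Si](C)(C)C(C)(C)C)cc(B2OC(C)(C)C(C)(C)O2)cc1O[Si](C)(C)C(C)(C)C | intermediate (not isolated)
7 | 3,5-bis(tert-butyldimethylsilyloxy)-4-(3-hydroxy-3-methylbutyl)phenol | CC(C)(O)CCc1c(O[Si](C)(C)C(C)(C)C)cc(O)cc1O[Si](C)(C)C(C)(C)C | intermediate
8 | 2,4-bis(tert-butyldimethylsilyloxy)-6-hydroxy-3-(3-hydroxy-3-methylbutyl)benzaldehyde | CC(C)(O)CCc1c(O[Si](C)(C)C(C)(C)C)cc(O)c(C=O)c1O[Si](C)(C)C(C)(C)C | intermediate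
9 | 2,4-bis(tert-butyldimethylsilyloxy)-6-(ethenyloxy)-3-(3-hydroxy-3-methylbutyl)benzaldehyde | CC(C)(O)CCc1c(O[Si](C)(C)C(C)(C)C)cc(OC=C)c(C=O)c1O[Si](C)(C)C(C)(C)C | intermediate
10 | resorcinol (benzene-1,3-diol) | Oc1cccc(O)c1 | starting material
11 | 1,3-bis(methoxymethoxy)benzene | COCOc1cccc(OCOC)c1 | intermediate
12 | prenyl bromide (1-bromo-3-methylbut-2-ene) | CC(C)=CCBr | starting material
13 | 2-lithio-1,3-bis(methoxymethoxy)benzene | [Li]c1c(OCOC)cccc1OCOC | intermediate (not isolated)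
14 | 1,3-bis(methoxymethoxy)-2-(3-methylbut-2-enyl)benzene | COCOc1cccc(OCOC)c1CC=C(C)C | intermediate
15 | 4-lithio-1,3-bis(methoxymethoxy)-2-(3-methylbut-2-enyl)benzene | [Li]c1ccc(OCOC)c(CC=C(C)C)c1OCOC | intermediate (not isolated)
16 | 1-[2,4-bis(methoxymethoxy)-3-(3-methylbut-2-enyl)phenyl]ethanone | CC(=O)c1ccc(OCOC)c(CC=C(C)C)c1OCOC | intermediate
17 | 1-[2,4-dihydroxy-3-(3-methylbut-2-enyl)phenyl]ethanone | CC(=O)c1ccc(O)c(CC=C(C)C)c1O | intermediate
18 | 1-[2,4-bis(tert-butyldimethylsilyloxy)-3-(3-methylbut-2-enyl)phenyl]ethanone | CC(=O)c1ccc(O[Si](C)(C)C(C)(C)C)c(CC=C(C)C)c1O[Si](C)(C)C(C)(C)C | intermediate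
19 | lithium 1-[2,4-bis(tert-butyldimethylsilyloxy)-3-(3-methylbut-2-enyl)phenyl]ethenolate | C=C(O[Li])c1ccc(O[Si](C)(C)C(C)(C)C)c(CC=C(C)C)c1O[Si](C)(C)C(C)(C)C | intermediate (not isolated)
20 | 1-[2,4-bis(tert-butyldimethylsilyloxy)-3-(3-methylbut-2-enyl)phenyl]ethenyl trifluoromethanesulfonate | C=C(OS(=O)(=O)C(F)(F)F)c1ccc(O[Si](C)(C)C(C)(C)C)c(CC=C(C)C)c1O[Si](C)(C)C(C)(C)C | intermediate
21 | {1-[2,4-bis(tert-butyldimethylsilyloxy)-3-(3-methylbut-2-enyl)phenyl]ethenyl}chromium dichloride | C=C([Cr](Cl)Cl)c1ccc(O[Si](C)(C)C(C)(C)C)c(CC=C(C)C)c1O[Si](C)(C)C(C)(C)C | intermediate (not isolated)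
22 | racemic 1-[2,4-bis(tert-butyldimethylsilyloxy)-6-(ethenyloxy)-3-(3-hydroxy-3-methylbutyl)phenyl]-2-[2,4-bis(tert-butyldimethylsilyloxy)-3-(3-methylbut-2-enyl)phenyl]prop-2-en-1-ol | C=C(C(O)c1c(OC=C)cc(O[Si](C)(C)C(C)(C)C)c(CCC(C)(C)O)c1O[Si](C)(C)C(C)(C)C)c1ccc(O[Si](C)(C)C(C)(C)C)c(CC=C(C)C)c1O[Si](C)(C)C(C)(C)C | intermediate
23 | 1-[2,4-bis(tert-butyldimethylsilyloxy)-6-(ethenyloxy)-3-(3-hydroxy-3-methylbutyl)phenyl]-2-[2,4-bis(tert-butyldimethylsilyloxy)-3-(3-methylbut-2-enyl)phenyl]prop-2-en-1-one | C=COc1cc(O[Si](C)(C)C(C)(C)C)c(CCC(C)(C)O)c(O[Si](C)(C)C(C)(C)C)c1C(=O)C(=C)c1ccc(O[Si](C)(C)C(C)(C)C)c(CC=C(C)C)c1O[Si](C)(C)C(C)(C)C | intermediate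
24 | 5,7-bis(tert-butyldimethylsilyloxy)-3-[2,4-bis(tert-butyldimethylsilyloxy)-3-(3-methylbut-2-enyl)phenyl]-6-(3-hydroxy-3-methylbutyl)-4H-chromen-4-one | CC(C)=CCc1c(O[Si](C)(C)C(C)(C)C)ccc(-c2coc3cc(O[Si](C)(C)C(C)(C)C)c(CCC(C)(C)O)c(O[Si](C)(C)C(C)(C)C)c3c2=O)c1O[Si](C)(C)C(C)(C)C | intermediate
25 | 5,7-dihydroxy-3-[2,4-dihydroxy-3-(3-methylbut-2-enyl)phenyl]-6-(3-hydroxy-3-methylbutyl)-4H-chromen-4-one (CNP0076924.0) | CC(C)=CCc1c(O)ccc(-c2coc3cc(O)c(CCC(C)(C)O)c(O)c3c2=O)c1O | target

Total step count: 15 (steps 1–5 to ring A fragment 9, steps 6–11 to ring B fragment 20, steps 12–15 after convergence).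
Longest linear sequence: 10 steps (resorcinol 10 to target 25 through steps 6–15).

Steps most likely to fail

Step 14. The aryloxycarbene formed on the vinyl ether may be too stabilised to add to the hindered, electron-poor enone alkene, so that the catalyst is trapped and decays while the enone slowly oligomerises. The fallback uses known chemistry, sets out from 23 and rejoins the route at 25. Dilute HCl in THF–H2O at rt hydrolyses the aryl vinyl ether to 1-[2,4-bis(tert-butyldimethylsilyloxy)-6-hydroxy-3-(3-hydroxy-3-methylbutyl)phenyl]-2-[2,4-bis(tert-butyldimethylsilyloxy)-3-(3-methylbut-2-enyl)phenyl]prop-2-en-1-one F1. On addition of Et3N the phenol of F1 closes onto the enone methylene by oxa-Michael addition to give the racemic isoflavanone 5,7-bis(tert-butyldimethylsilyloxy)-3-[2,4-bis(tert-butyldimethylsilyloxy)-3-(3-methylbut-2-enyl)phenyl]-6-(3-hydroxy-3-methylbutyl)chroman-4-one F2. TMSOTf and Et3N in CH2Cl2 at 0 °C convert F2 into the bis(trimethylsilyl) derivative 5,7-bis(tert-butyldimethylsilyloxy)-3-[2,4-bis(tert-butyldimethylsilyloxy)-3-(3-methylbut-2-enyl)phenyl]-6-[3-methyl-3-(trimethylsilyloxy)butyl]-4-(trimethylsilyloxy)-2H-chromene F3. Saegusa–Ito oxidation with Pd(OAc)2 in MeCN then gives 5,7-bis(tert-butyldimethylsilyloxy)-3-[2,4-bis(tert-butyldimethylsilyloxy)-3-(3-methylbut-2-enyl)phenyl]-6-[3-methyl-3-(trimethylsilyloxy)butyl]-4H-chromen-4-one F4. The conditions of step 15 remove all five silyl groups from F4 and give 25.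

Step 12. Addition of the alkenylchromium species to the doubly ortho-substituted, electron-rich aldehyde may be slow, with competing protodemetalation and solvolysis of the electron-rich alkenyl triflate. The fallback sets out from ketone 18 and rejoins at 22. Hydrazine hydrate and Et3N in EtOH give 1-[2,4-bis(tert-butyldimethylsilyloxy)-3-(3-methylbut-2-enyl)phenyl]ethanone hydrazone F5. Barton vinyl iodide synthesis (I2, tetramethylguanidine, THF, 0 °C) converts it into 1-[2,4-bis(tert-butyldimethylsilyloxy)-3-(3-methylbut-2-enyl)phenyl]-1-iodoethene F6. Iodine–lithium exchange with t-BuLi (2 equiv) in Et2O at −78 °C gives {1-[2,4-bis(tert-butyldimethylsilyloxy)-3-(3-methylbut-2-enyl)phenyl]ethenyl}lithium F7. F7 is used in excess because the tertiary hydroxyl of 9 consumes one equivalent, and it is kept at −78 °C to suppress silyl migration from oxygen to carbon; addition to aldehyde 9 gives 22.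

Step 5. Chelation of copper by the ortho-hydroxy aldehyde may stall transfer of the vinyl group. The fallback sets out from phenol 7, rejoins at 9 and also bypasses step 4. NBS (1 equiv) in CH2Cl2 at −78 °C gives 2-bromo-3,5-bis(tert-butyldimethylsilyloxy)-4-(3-hydroxy-3-methylbutyl)phenol F8. This non-chelating phenol is O-vinylated with Cu(OAc)2 and the trivinylboroxine–pyridine complex to 4-[3-bromo-2,6-bis(tert-butyldimethylsilyloxy)-4-(ethenyloxy)phenyl]-2-methylbutan-2-ol F9. n-BuLi (2.2 equiv) in THF at −78 °C deprotonates the alcohol and exchanges the bromine to give the lithium alkoxide of 4-[2,6-bis(tert-butyldimethylsilyloxy)-4-(ethenyloxy)-3-lithiophenyl]-2-methylbutan-2-ol F10, which is formylated with DMF to 9.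

Further compounds
F1 | step 14 | 1-[2,4-bis(tert-butyldimethylsilyloxy)-6-hydroxy-3-(3-hydroxy-3-methylbutyl)phenyl]-2-[2,4-bis(tert-butyldimethylsilyloxy)-3-(3-methylbut-2-enyl)phenyl]prop-2-en-1-one | C=C(C(=O)c1c(O)cc(O[Si](C)(C)C(C)(C)C)c(CCC(C)(C)O)c1O[Si](C)(C)C(C)(C)C)c1ccc(O[Si](C)(C)C(C)(C)C)c(CC=C(C)C)c1O[Si](C)(C)C(C)(C)C
F2 | step 14 | racemic 5,7-bis(tert-butyldimethylsilyloxy)-3-[2,4-bis(tert-butyldimethylsilyloxy)-3-(3-methylbut-2-enyl)phenyl]-6-(3-hydroxy-3-methylbutyl)chroman-4-one | CC(C)=CCc1c(O[Si](C)(C)C(C)(C)C)ccc(C2COc3cc(O[Si](C)(C)C(C)(C)C)c(CCC(C)(C)O)c(O[Si](C)(C)C(C)(C)C)c3C2=O)c1O[Si](C)(C)C(C)(C)C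
F3 | step 14 | 5,7-bis(tert-butyldimethylsilyloxy)-3-[2,4-bis(tert-butyldimethylsilyloxy)-3-(3-methylbut-2-enyl)phenyl]-6-[3-methyl-3-(trimethylsilyloxy)butyl]-4-(trimethylsilyloxy)-2H-chromene | CC(C)=CCc1c(O[Si](C)(C)C(C)(C)C)ccc(C2=C(O[Si](C)(C)C)c3c(O[Si](C)(C)C(C)(C)C)c(CCC(C)(C)O[Si](C)(C)C)c(O[Si](C)(C)C(C)(C)C)cc3OC2)c1O[Si](C)(C)C(C)(C)C
F4 | step 14 | 5,7-bis(tert-butyldimethylsilyloxy)-3-[2,4-bis(tert-butyldimethylsilyloxy)-3-(3-methylbut-2-enyl)phenyl]-6-[3-methyl-3-(trimethylsilyloxy)butyl]-4H-chromen-4-one | CC(C)=CCc1c(O[Si](C)(C)C(C)(C)C)ccc(-c2coc3cc(O[Si](C)(C)C(C)(C)C)c(CCC(C)(C)O[Si](C)(C)C)c(O[Si](C)(C)C(C)(C)C)c3c2=O)c1O[Si](C)(C)C(C)(C)C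
F5 | step 12 | 1-[2,4-bis(tert-butyldimethylsilyloxy)-3-(3-methylbut-2-enyl)phenyl]ethanone hydrazone (E/Z not defined) | CC(=NN)c1ccc(O[Si](C)(C)C(C)(C)C)c(CC=C(C)C)c1O[Si](C)(C)C(C)(C)C
F6 | step 12 | 1-[2,4-bis(tert-butyldimethylsilyloxy)-3-(3-methylbut-2-enyl)phenyl]-1-iodoethene | C=C(I)c1ccc(O[Si](C)(C)C(C)(C)C)c(CC=C(C)C)c1O[Si](C)(C)C(C)(C)C
F7 | step 12 | {1-[2,4-bis(tert-butyldimethylsilyloxy)-3-(3-methylbut-2-enyl)phenyl]ethenyl}lithium | [Li]C(=C)c1ccc(O[Si](C)(C)C(C)(C)C)c(CC=C(C)C)c1O[Si](C)(C)C(C)(C)C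
F8 | step 5 | 2-bromo-3,5-bis(tert-butyldimethylsilyloxy)-4-(3-hydroxy-3-methylbutyl)phenol | CC(C)(O)CCc1c(O[Si](C)(C)C(C)(C)C)cc(O)c(Br)c1O[Si](C)(C)C(C)(C)C
F9 | step 5 | 4-[3-bromo-2,6-bis(tert-butyldimethylsilyloxy)-4-(ethenyloxy)phenyl]-2-methylbutan-2-ol | CC(C)(O)CCc1c(O[Si](C)(C)C(C)(C)C)cc(OC=C)c(Br)c1O[Si](C)(C)C(C)(C)C
F10 | step 5 | lithium alkoxide of 4-[2,6-bis(tert-butyldimethylsilyloxy)-4-(ethenyloxy)-3-lithiophenyl]-2-methylbutan-2-ol | [Li]OC(C)(C)CCc1c(O[Si](C)(C)C(C)(C)C)cc(OC=C)c([Li])c1O[Si](C)(C)C(C)(C)C
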